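**Retrosynthetic overview**
- Feature: in ring C the carbonyl carbon C4 is a single-carbon bridge between A-ring carbon C4a and the oxygen-bearing C3. It can therefore enter the molecule as carbon monoxide.
- Late stage: the sulfate goes onto the free C3–OH of 3'-O-benzylombuin. C5–OH is chelated to C4=O and every other phenol is etherified. The 3'-O-benzyl group comes off last.
- Ring C (O1–C2 bond) comes from an acyclic 2-(methoxymethoxy)-1,3-diaryl-1,3-diketone by acid MOM removal and cyclodehydration.
- The diketone is cut at C4a–C4 and C4–C3 together, giving the mirror-symmetric A-ring iodide, CO and the enolate of the B-ring α-MOM-oxy ketone (Pd-catalysed carbonylative α-arylation).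
- Ring order: rings A and B are bought as arenes (5-methoxyresorcinol and 3'-hydroxy-4'-methoxyacetophenone). Ring C is the only ring built, in step 7.

Key step: step 6

Assumption: the target has no stereocentre and no stereogenic axis, so no enantiomer has to be selected; because it is drawn as the free hydrogen sulfate, the sulfate is carried as its triethylammonium salt and protonated only in the last operation.

**Step 1**
Reactants: 1 5-methoxyresorcinol
Product: 2 1-methoxy-3,5-bis(methoxymethoxy)benzene
Conditions: NaH (2.4 equiv), MOMCl (2.4 equiv), DMF, 0 °C → rt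
Reagents that add atoms: chloromethyl methyl ether (MOMCl), COCCl
Why: Williamson-type O-alkylation (MOM acetal formation) of the two equivalent phenoxides with the hard electrophile MOMCl should occur on oxygen only and installs the groups that direct the lithiation and later fall off in acid.

**Step 2**
Reactants: 2 1-methoxy-3,5-bis(methoxymethoxy)benzene
Product: 4 2-iodo-5-methoxy-1,3-bis(methoxymethoxy)benzene, via aryllithium 3 (not isolated)
Conditions: n-BuLi (1.1 equiv), THF, 0 °C, 1 h; I2 (1.2 equiv), THF, −78 °C → rt; aq. Na2S2O3 wash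
Reagents that add atoms: iodine, II; n-butyllithium, [Li]CCCC (lithium in 3 only)
Why: Directed ortho-metalation, in which the C–H between the two chelating OMOM groups (stronger directors than OMe, acting together) should be lithiated in preference to the OMOM/OMe-flanked positions, and iodine traps aryllithium 3 to give an iodide with a mirror plane through C2 and C5.

**Step 3**
Reactants: 5 3'-hydroxy-4'-methoxyacetophenone
Product: 6 3'-benzyloxy-4'-methoxyacetophenone
Conditions: BnBr (1.1 equiv), K2CO3 (1.5 equiv), DMF, 50 °C
Reagents that add atoms: benzyl bromide, BrCc1ccccc1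
Why: Williamson ether synthesis on the only phenol gives a benzyl ether that tolerates strong base, Pd(0)/CO and methanolic acid and is removable by hydrogenolysis at the end.

**Step 4**
Reactants: 6 3'-benzyloxy-4'-methoxyacetophenone
Product: 8 1-(3-benzyloxy-4-methoxyphenyl)-2-hydroxyethanone, via hydroxy dimethyl ketal 7 (not isolated)
Conditions: PhI(OAc)2 (1.1 equiv), KOH (3 equiv), MeOH, 0 °C → rt; then 2 M HCl, THF, rt
Reagents that add atoms: water, O (new carbonyl oxygen of 8); methanol, CO (the two ketal OMe groups of 7 only)
Why: Moriarty hypervalent-iodine α-hydroxylation, in which the enolate binds I(III), methoxide adds to the carbonyl, the alkoxide expels PhI to form a methoxy-oxirane that methoxide opens to ketal 7, and dilute acid hydrolyses the ketal to the α-hydroxy ketone without touching the aryl ethers.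

**Step 5**
Reactants: 8 1-(3-benzyloxy-4-methoxyphenyl)-2-hydroxyethanone
Product: 9 1-(3-benzyloxy-4-methoxyphenyl)-2-(methoxymethoxy)ethanone
Conditions: MOMCl (1.5 equiv), i-Pr2NEt (2 equiv), CH2Cl2, 0 °C → rt
Reagents that add atoms: chloromethyl methyl ether (MOMCl), COCCl
Why: MOM acetal formation on the primary alcohol under an amine base too weak to enolise the ketone masks the future C3 oxygen with the same acid-labile group used on ring A, so one acid treatment later frees all three oxygens.

**Step 6**
Reactants: 4 2-iodo-5-methoxy-1,3-bis(methoxymethoxy)benzene, 9 1-(3-benzyloxy-4-methoxyphenyl)-2-(methoxymethoxy)ethanone, 10 carbon monoxide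
Product: 13 1-(3-benzyloxy-4-methoxyphenyl)-3-[4-methoxy-2,6-bis(methoxymethoxy)phenyl]-2-(methoxymethoxy)propane-1,3-dione (racemic, labile centre), via sodium enolate 11 (not isolated), via sodium diketonate 12 (not isolated)
Conditions: 9 (2.1 equiv), NaHMDS (2.0 equiv), THF, 0 °C, 15 min; then 4 (1.0 equiv), Pd(dba)2 (5 mol%), DPPP (6 mol%), CO (ca. 1 atm, sealed vessel), THF, 80 °C; AcOH quench; surplus 9 recovered
Reagents that add atoms: carbon monoxide 10, [C-]#[O+]; NaHMDS, C[Si](C)(C)[N-][Si](C)(C)C.[Na+] (sodium in 11 and 12 only)
Why: Pd(0)/DPPP adds oxidatively into the C–I bond of 4, the crowded aryl–Pd takes up CO by migratory insertion to an aroyl–Pd species (C4a–C4), enolate 11 replaces iodide on palladium and C–C reductive elimination forms C4–C3, which is the known palladium-catalysed carbonylative α-arylation of aryl alkyl ketones with aryl iodides (α-substituted enolates included), applied here to an α-alkoxy member. No ring closes in this step. The one new stereocentre (the future C3) sits between two carbonyl groups, forms racemic and labile, and becomes sp2 in step 7, so nothing needs to control it. The first selectivity needed is carbonylative over direct arylation, and the two ortho OMOM groups of 4 secure it because they slow aryl–enolate reductive elimination while insertion of the small CO ligand relieves strain at the metal. The second is C- over O-acylation: the chelating bisphosphine holds the aroyl group and the carbon-bound enolate cis, any enol ester formed can still transfer its acyl group to excess 11, and the product drains into diketonate 12, which also blocks a second acylation. Using a second equivalent of 11 as the base, rather than excess amide, keeps free NaHMDS away from the aroyl–Pd intermediate.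

**Step 7**
Reactants: 13 the 2-(methoxymethoxy)-1,3-diketone
Product: 15 2-(3-benzyloxy-4-methoxyphenyl)-3,5-dihydroxy-7-methoxy-4H-chromen-4-one (3'-O-benzylombuin), via triol diketone 14 (not isolated)
Conditions: conc. HCl (cat., ca. 5 vol%), MeOH–THF 3:1, 60 °C
Reagents that add atoms: none
Why: Acid-catalysed transacetalisation to methanol removes the three MOM groups (the formaldehyde equivalent is trapped as its dimethyl acetal, away from the electron-rich A ring), either of the two equivalent ortho phenols of 14 adds to the B-ring carbonyl (6-exo-trig hemiketal, O1–C2), and loss of water gives the conjugated 4-pyranone as in the cyclodehydration that ends a Baker–Venkataraman flavone synthesis, leaving 5-OH/7-OMe and turning the labile centre into sp2 C3.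

**Step 8**
Reactants: 15 3'-O-benzylombuin
Product: 16 triethylammonium 2-(3-benzyloxy-4-methoxyphenyl)-5-hydroxy-7-methoxy-4-oxo-4H-chromen-3-yl sulfate
Conditions: SO3·NEt3 (2 equiv), Et3N (2 equiv), DMF, 45 °C; Sephadex LH-20 (MeOH)
Reagents that add atoms: sulfur trioxide–triethylamine complex, CC[N+](CC)(CC)S(=O)(=O)[O-]
Why: O-sulfation with an amine–SO3 complex should take only C3–OH, because C5–OH is locked in a six-membered hydrogen bond to C4=O (the least reactive hydroxyl of a flavonol) and all other phenols are etherified.

**Step 9**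
Reactants: 16 the triethylammonium 3'-O-benzyl sulfate
Product: 18 ombuin 3-O-sulfate (target), via triethylammonium salt 17 (not isolated)
Conditions: H2 (1 atm), 10% Pd/C, MeOH, rt; filter; Dowex 50WX8 (H+ form), MeOH–H2O, 0 °C; immediate freeze-drying
Reagents that add atoms: none
Why: Benzyl aryl ether hydrogenolysis at neutral pH should spare the sulfate monoester salt, the tetrasubstituted conjugated C2=C3 bond and the methyl ethers, and cold cation exchange swaps Et3NH+ for H+ to give the hydrogen sulfate as drawn.

**Compound list**
1 | 5-methoxyresorcinol | COc1cc(O)cc(O)c1 | starting material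
2 | 1-methoxy-3,5-bis(methoxymethoxy)benzene | COCOc1cc(OC)cc(OCOC)c1 | intermediate
3 | 4-methoxy-2,6-bis(methoxymethoxy)phenyllithium | [Li]c1c(OCOC)cc(OC)cc1OCOC | intermediate (not isolated)
4 | 2-iodo-5-methoxy-1,3-bis(methoxymethoxy)benzene | COCOc1cc(OC)cc(OCOC)c1I | intermediate
5 | 3'-hydroxy-4'-methoxyacetophenone | CC(=O)c1ccc(OC)c(O)c1 | starting material
6 | 3'-benzyloxy-4'-methoxyacetophenone | CC(=O)c1ccc(OC)c(OCc2ccccc2)c1 | intermediate
7 | 2-(3-benzyloxy-4-methoxyphenyl)-2,2-dimethoxyethanol | COC(CO)(OC)c1ccc(OC)c(OCc2ccccc2)c1 | intermediate (not isolated)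
8 | 1-(3-benzyloxy-4-methoxyphenyl)-2-hydroxyethanone | O=C(CO)c1ccc(OC)c(OCc2ccccc2)c1 | intermediate
9 | 1-(3-benzyloxy-4-methoxyphenyl)-2-(methoxymethoxy)ethanone | COCOCC(=O)c1ccc(OC)c(OCc2ccccc2)c1 | intermediate
10 | carbon monoxide | [C-]#[O+] | starting material
11 | sodium (Z)-enolate of 9 | COCO/C=C(\[O-])c1ccc(OC)c(OCc2ccccc2)c1.[Na+] | intermediate (not isolated)
12 | sodium enolate of diketone 13 | COCOc1cc(OC)cc(OCOC)c1C(=O)C(OCOC)=C([O-])c1ccc(OC)c(OCc2ccccc2)c1.[Na+] | intermediate (not isolated)
13 | 1-(3-benzyloxy-4-methoxyphenyl)-3-[4-methoxy-2,6-bis(methoxymethoxy)phenyl]-2-(methoxymethoxy)propane-1,3-dione (racemic) | COCOc1cc(OC)cc(OCOC)c1C(=O)C(OCOC)C(=O)c1ccc(OC)c(OCc2ccccc2)c1 | intermediate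
14 | 1-(3-benzyloxy-4-methoxyphenyl)-3-(2,6-dihydroxy-4-methoxyphenyl)-2-hydroxypropane-1,3-dione (racemic) | COc1cc(O)c(C(=O)C(O)C(=O)c2ccc(OC)c(OCc3ccccc3)c2)c(O)c1 | intermediate (not isolated)
15 | 2-(3-benzyloxy-4-methoxyphenyl)-3,5-dihydroxy-7-methoxy-4H-chromen-4-one | COc1cc(O)c2c(=O)c(O)c(-c3ccc(OC)c(OCc4ccccc4)c3)oc2c1 | intermediate
16 | triethylammonium 2-(3-benzyloxy-4-methoxyphenyl)-5-hydroxy-7-methoxy-4-oxo-4H-chromen-3-yl sulfate | COc1cc(O)c2c(=O)c(OS(=O)(=O)[O-])c(-c3ccc(OC)c(OCc4ccccc4)c3)oc2c1.CC[NH+](CC)CC | intermediate
17 | triethylammonium salt of ombuin 3-O-sulfate | COc1cc(O)c2c(=O)c(OS(=O)(=O)[O-])c(-c3ccc(OC)c(O)c3)oc2c1.CC[NH+](CC)CC | intermediate (not isolated)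
18 | ombuin 3-O-sulfate | COc1cc(O)c2c(=O)c(OS(=O)(=O)O)c(-c3ccc(OC)c(O)c3)oc2c1 | target

**Total step count:** 9
**Longest linear sequence:** 7 steps (5 → 6 → 8 → 9 → 13 → 15 → 16 → 18; the A-ring branch 1 → 2 → 4 joins at step 6)

**Steps most likely to fail**

1. **Step 6.** Capture of the hindered aroyl–palladium species by the secondary alkoxy enolate may be slow. Proto-deiodination, O-acylation or interception by silazane could then take over.
   - The fallback supplies C4 as a formyl carbon instead of CO. It sets out from 2 and 9 and comes back at 13.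
   - Aryllithium 3, generated as in step 2, is quenched with DMF to give 4-methoxy-2,6-bis(methoxymethoxy)benzaldehyde F1.
   - The lithium enolate of 9 (LDA, THF, −78 °C) adds to it in an aldol reaction. This gives 1-(3-benzyloxy-4-methoxyphenyl)-3-hydroxy-3-[4-methoxy-2,6-bis(methoxymethoxy)phenyl]-2-(methoxymethoxy)propan-1-one F2 as a diastereomer mixture, which is of no consequence.
   - Dess–Martin oxidation of the carbinol then delivers diketone 13.

2. **Step 9.** The sulfate ester may hydrolyse while the ionic substrate is being debenzylated or handled, and salts 16/17 are hard to purify.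
   - The fallback introduces the sulfate as a neutral, chromatographable diester. It sets out from 15, bypasses 16 and 17, and comes back at 18.
   - 2,2,2-Trichloroethyl chlorosulfate, Et3N and DMAP in THF should give 2-(3-benzyloxy-4-methoxyphenyl)-5-hydroxy-7-methoxy-4-oxo-4H-chromen-3-yl 2,2,2-trichloroethyl sulfate F3.
   - Buffered transfer hydrogenolysis (Pd/C, HCO2NH4, MeOH) removes the trichloroethyl and benzyl groups in one operation to give the ammonium salt of ombuin 3-O-sulfate F4.
   - The same cold H+ exchange converts this salt into 18.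

3. **Step 7.** Once C3–OH is free in hot acidic methanol, retro-Claisen methanolysis of the non-enolised diketone may compete with ring closure, or the reaction may stall at the hemiketal.
   - The fallback closes ring C first, in an aprotic medium, with the C3 oxygen still masked. It sets out from 13 and comes back at 15.
   - Silica-supported NaHSO4 in CH2Cl2 is selective for aryl MOM ethers. Brief warming in toluene over the same solid acid should follow and give 2-(3-benzyloxy-4-methoxyphenyl)-5-hydroxy-7-methoxy-3-(methoxymethoxy)-4H-chromen-4-one F5.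
   - This robust flavone then loses its last MOM group with HCl in MeOH at rt to give 15.

**Further compounds**
F1 | step 6 | 4-methoxy-2,6-bis(methoxymethoxy)benzaldehyde | COCOc1cc(OC)cc(OCOC)c1C=O
F2 | step 6 | 1-(3-benzyloxy-4-methoxyphenyl)-3-hydroxy-3-[4-methoxy-2,6-bis(methoxymethoxy)phenyl]-2-(methoxymethoxy)propan-1-one (diastereomer mixture, racemic) | COCOc1cc(OC)cc(OCOC)c1C(O)C(OCOC)C(=O)c1ccc(OC)c(OCc2ccccc2)c1
F3 | step 9 | 2-(3-benzyloxy-4-methoxyphenyl)-5-hydroxy-7-methoxy-4-oxo-4H-chromen-3-yl 2,2,2-trichloroethyl sulfate | COc1cc(O)c2c(=O)c(OS(=O)(=O)OCC(Cl)(Cl)Cl)c(-c3ccc(OC)c(OCc4ccccc4)c3)oc2c1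
F4 | step 9 | ammonium salt of ombuin 3-O-sulfate | COc1cc(O)c2c(=O)c(OS(=O)(=O)[O-])c(-c3ccc(OC)c(O)c3)oc2c1.[NH4+]
F5 | step 7 | 2-(3-benzyloxy-4-methoxyphenyl)-5-hydroxy-7-methoxy-3-(methoxymethoxy)-4H-chromen-4-one | COCOc1c(-c2ccc(OC)c(OCc3ccccc3)c2)oc2cc(OC)cc(O)c2c1=O
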